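**Retrosynthetic overview**
1. Feature: on ring A (the anisole ring) the bridge carbon sits at C1, para to the OMe-bearing C4 and meta to the aryloxy-bearing C3. Ring A plus both carbons of the A–D bridge is therefore the skeleton of 3-hydroxy-4-methoxyacetophenone: its C=O carbon is the ring A benzylic carbon, and its CH3 carbon is the carbon bound to C3 of the meta-phenylene ring D.
2. Endgame: the CH2 next to ring A is traced back to C=O and the ring C phenol to its benzyl ether; one acidic hydrogenation removes both.
3. Key disconnection: the CH2–C3(ring D) bond of this macrocyclic deoxybenzoin, made by intramolecular palladium-catalysed enolate arylation of an open-chain methyl ketone/aryl bromide. This closes the only ring that must be built, the 20-membered macrocycle; the four benzene rings are bought.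
4. Open chain: the B–C CH2CH2 bridge comes from a Wittig olefination and a diimide reduction. The A–O–B and C–O–D ethers come from two SNAr reactions on para-fluorobenzaldehydes.
5. The ketone travels as a dioxolane through all basic aldehyde chemistry and is released just before ring closure.

Key step: step 10

Remark: the target has no stereocentre and no stereogenic double bond, so no step has to control configuration. The Wittig alkene is carried on as an E/Z mixture because the next step erases its geometry.

**Route**

Step 1
Reactants: 1 3-hydroxy-4-methoxyacetophenone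
Product: 2 2-methoxy-5-(2-methyl-1,3-dioxolan-2-yl)phenol
Conditions: HOCH2CH2OH (5 equiv), p-TsOH·H2O (cat.), toluene, Dean–Stark, reflux; Et3N quench
Reagents that add atoms: ethylene glycol, OCCO
Why: Acid-catalysed ketalisation driven by azeotropic water removal masks the enolisable methyl ketone, which could otherwise undergo Claisen–Schmidt condensation with the aldehydes of steps 2 and 7, and it leaves the phenol free.

Step 2
Reactants: 2 2-methoxy-5-(2-methyl-1,3-dioxolan-2-yl)phenol; 3 4-fluorobenzaldehyde
Product: 4 4-[2-methoxy-5-(2-methyl-1,3-dioxolan-2-yl)phenoxy]benzaldehyde (rings A and B)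
Conditions: K2CO3, DMF, 120 °C
Reagents that add atoms: none
Why: Nucleophilic aromatic substitution (SNAr), in which the phenoxide of 2 adds at the carbon para to the formyl group of 3 and fluoride leaves from the Meisenheimer adduct, while the dioxolane is inert to carbonate.

Step 3
Reactants: 5 4-fluoro-3-hydroxybenzaldehyde
Product: 6 3-(benzyloxy)-4-fluorobenzaldehyde
Conditions: BnBr, K2CO3, DMF, rt
Reagents that add atoms: benzyl bromide, BrCc1ccccc1
Why: Williamson ether synthesis; the benzyl ether keeps the ring C phenol from competing as a nucleophile in step 4 and from consuming base in steps 7 and 10, and it is cleaved in the final hydrogenation at no extra cost.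

Step 4
Reactants: 6 3-(benzyloxy)-4-fluorobenzaldehyde; 7 3-bromophenol
Product: 8 3-(benzyloxy)-4-(3-bromophenoxy)benzaldehyde (rings C and D)
Conditions: K2CO3, DMF, 140 °C
Reagents that add atoms: none
Why: SNAr in which only the C–F bond para to the formyl group is activated, so the C–Br bond of 7 stays untouched, and the higher temperature offsets the donor effect of the ortho benzyloxy group.

Step 5
Reactants: 8 3-(benzyloxy)-4-(3-bromophenoxy)benzaldehyde
Product: 9 [3-(benzyloxy)-4-(3-bromophenoxy)phenyl]methanol
Conditions: NaBH4, MeOH/THF, 0 °C
Reagents that add atoms: none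
Why: Borohydride reduction of an aromatic aldehyde, which affects neither the aryl bromide nor the benzyl ether.

Step 6
Reactants: 9 [3-(benzyloxy)-4-(3-bromophenoxy)phenyl]methanol
Product: 10 [3-(benzyloxy)-4-(3-bromophenoxy)benzyl]triphenylphosphonium bromide
Conditions: PPh3·HBr, MeCN, reflux
Reagents that add atoms: triphenylphosphine hydrobromide, [Br-].[PH+](c1ccccc1)(c1ccccc1)c1ccccc1
Why: Direct phosphonium salt formation from a benzylic alcohol, in which HBr activates the benzylic C–O bond (stabilised by the para aryloxy group) and PPh3 captures the carbon, saving a separate bromination and sparing the aryl benzyl ether.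

Step 7
Reactants: 10 [3-(benzyloxy)-4-(3-bromophenoxy)benzyl]triphenylphosphonium bromide; 4 4-[2-methoxy-5-(2-methyl-1,3-dioxolan-2-yl)phenoxy]benzaldehyde
Product: 12 open-chain stilbene ketal (E/Z mixture; rings A–B–C–D in one chain), via benzylidene phosphorane 11 (not isolated)
Conditions: KOtBu, THF, 0 °C; then 4, 0 °C to rt
Reagents that add atoms: none
Why: Wittig olefination of a semistabilised benzylic ylide with an aromatic aldehyde joins the two halves through the two carbons of the B–C bridge, and the ketal, aryl bromide and benzyl ether tolerate the base at this temperature.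

Step 8
Reactants: 12 open-chain stilbene ketal
Product: 13 open-chain bibenzyl ketal
Conditions: 2-nitrobenzenesulfonohydrazide (excess, in portions), Et3N, CH2Cl2, rt
Reagents that add atoms: none
Why: Diimide reduction, whose concerted syn transfer of two hydrogens saturates the only C=C bond without touching C–Br or O-benzyl, while the anhydrous amine-buffered medium keeps the acid-labile dioxolane closed so that no sulfonylhydrazone can form at the ketone carbon.

Step 9
Reactants: 13 open-chain bibenzyl ketal
Product: 14 1-{3-[4-(2-{3-(benzyloxy)-4-(3-bromophenoxy)phenyl}ethyl)phenoxy]-4-methoxyphenyl}ethan-1-one (seco methyl ketone aryl bromide)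
Conditions: 1 M HCl, THF, rt
Reagents that add atoms: water, O
Why: Acid-catalysed ketal hydrolysis, fast here because the para methoxy group stabilises the oxocarbenium ion, under conditions to which the ethers and the aryl bromide are inert.

Step 10
Reactants: 14 seco methyl ketone aryl bromide
Product: 16 macrocyclic aryl ketone benzyl ether (20-membered ring; ring D–CH2–C(=O)–ring A), via macrocyclic sodium enolate 15 (not isolated)
Conditions: Pd(OAc)2 (10 mol %), XPhos (2-dicyclohexylphosphino-2',4',6'-triisopropylbiphenyl, 20 mol %), NaOtBu (2.5 equiv), toluene, 90 °C, 14 added by syringe pump over 12 h (final 2 mM); then AcOH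
Reagents that add atoms: none
Why: Proposed new method: zerovalent palladium carrying one XPhos inserts into the ring D C–Br bond, the sodium enolate of the ring A methyl ketone takes the place of bromide on the divalent arylpalladium centre, and C–C reductive elimination from the carbon-bound enolate joins the former CH3 carbon to C3 of ring D. The closest known reaction type is the palladium-catalysed α-arylation of aryl methyl ketones with aryl bromides, which is routine between two molecules and for small rings but has not been shown for a ring of this size. The one ring formed is the 20-membered macrocycle, closed end to end through a large palladacycle with all four arenes and both diaryl ethers already in place, and no stereocentre is created. The step needs a single arylation by the tethered bromide instead of chain growth; the substrate has only one enolisable carbon, and syringe-pump addition keeps unreacted 14 so dilute that the unimolecular closure should outrun bimolecular coupling. The deoxybenzoin formed is far more acidic than 14, so the second equivalent of base holds it as the hindered, delocalised enolate 15, which the bulky monophosphine catalyst should not arylate again before the acetic acid quench. The meta linkages at rings A and D and the flexible CH2CH2 bridge should let the chain fold without strain, and the benzyl and diaryl ethers react neither with NaOtBu nor with the catalyst.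

Step 11
Reactants: 16 macrocyclic aryl ketone benzyl ether
Product: 19 pakyonol, via macrocyclic keto phenol 17 (not isolated), via macrocyclic benzylic alcohol 18 (not isolated)
Conditions: H2 (4 bar), 10% Pd/C, EtOH/THF, conc. HCl (cat.), 40 °C
Reagents that add atoms: none
Why: Heterogeneous hydrogenation and hydrogenolysis, in which the aryl benzyl ether should cleave first, the para-methoxyaryl ketone is reduced to the benzylic alcohol, and acid-assisted C–O hydrogenolysis at that electron-rich benzylic carbon gives the CH2CH2 bridge, so the transient stereocentre of 18 disappears.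

**Compound list**
1 | 3-hydroxy-4-methoxyacetophenone | CC(=O)c1ccc(OC)c(O)c1 | starting material
2 | 2-methoxy-5-(2-methyl-1,3-dioxolan-2-yl)phenol | COc1ccc(cc1O)C1(C)OCCO1 | intermediate
3 | 4-fluorobenzaldehyde | O=Cc1ccc(F)cc1 | starting material
4 | 4-[2-methoxy-5-(2-methyl-1,3-dioxolan-2-yl)phenoxy]benzaldehyde | COc1ccc(cc1Oc1ccc(C=O)cc1)C1(C)OCCO1 | intermediate
5 | 4-fluoro-3-hydroxybenzaldehyde | O=Cc1ccc(F)c(O)c1 | starting material
6 | 3-(benzyloxy)-4-fluorobenzaldehyde | O=Cc1ccc(F)c(OCc2ccccc2)c1 | intermediate
7 | 3-bromophenol | Oc1cccc(Br)c1 | starting material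
8 | 3-(benzyloxy)-4-(3-bromophenoxy)benzaldehyde | O=Cc1ccc(Oc2cccc(Br)c2)c(OCc2ccccc2)c1 | intermediate
9 | [3-(benzyloxy)-4-(3-bromophenoxy)phenyl]methanol | OCc1ccc(Oc2cccc(Br)c2)c(OCc2ccccc2)c1 | intermediate
10 | [3-(benzyloxy)-4-(3-bromophenoxy)benzyl]triphenylphosphonium bromide | [Br-].Brc1cccc(Oc2ccc(C[P+](c3ccccc3)(c3ccccc3)c3ccccc3)cc2OCc2ccccc2)c1 | intermediate
11 | [3-(benzyloxy)-4-(3-bromophenoxy)benzylidene]triphenylphosphorane (ylide, not isolated) | Brc1cccc(Oc2ccc(C=P(c3ccccc3)(c3ccccc3)c3ccccc3)cc2OCc2ccccc2)c1 | intermediate
12 | 2-{3-[4-(2-{3-(benzyloxy)-4-(3-bromophenoxy)phenyl}ethenyl)phenoxy]-4-methoxyphenyl}-2-methyl-1,3-dioxolane (E/Z mixture, geometry left open) | COc1ccc(cc1Oc1ccc(C=Cc2ccc(Oc3cccc(Br)c3)c(OCc3ccccc3)c2)cc1)C1(C)OCCO1 | intermediate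
13 | 2-{3-[4-(2-{3-(benzyloxy)-4-(3-bromophenoxy)phenyl}ethyl)phenoxy]-4-methoxyphenyl}-2-methyl-1,3-dioxolane | COc1ccc(cc1Oc1ccc(CCc2ccc(Oc3cccc(Br)c3)c(OCc3ccccc3)c2)cc1)C1(C)OCCO1 | intermediate
14 | 1-{3-[4-(2-{3-(benzyloxy)-4-(3-bromophenoxy)phenyl}ethyl)phenoxy]-4-methoxyphenyl}ethan-1-one (key-step precursor) | COc1ccc(C(C)=O)cc1Oc1ccc(CCc2ccc(Oc3cccc(Br)c3)c(OCc3ccccc3)c2)cc1 | intermediate
15 | sodium enolate of macrocyclic ketone 16 (not isolated; enolate geometry not fixed and of no consequence) | [Na+].COc1ccc2cc1Oc1ccc(cc1)CCc1ccc(c(OCc3ccccc3)c1)Oc1cccc(c1)C=C2[O-] | intermediate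
16 | macrocyclic aryl ketone benzyl ether (key-step product; oxo group on the bridge carbon next to ring A) | COc1ccc2cc1Oc1ccc(cc1)CCc1ccc(c(OCc3ccccc3)c1)Oc1cccc(c1)CC2=O | intermediate
17 | macrocyclic keto phenol (debenzylated 16, not isolated) | COc1ccc2cc1Oc1ccc(cc1)CCc1ccc(c(O)c1)Oc1cccc(c1)CC2=O | intermediate
18 | macrocyclic benzylic alcohol (racemic, not isolated) | COc1ccc2cc1Oc1ccc(cc1)CCc1ccc(c(O)c1)Oc1cccc(c1)CC2O | intermediate
19 | pakyonol | COc1ccc2cc1Oc1ccc(cc1)CCc1ccc(c(O)c1)Oc1cccc(c1)CC2 | target

**Step count**
- Total steps: 11.
- Longest linear sequence: 9 steps (5 → 6 → 8 → 9 → 10 → 12 → 13 → 14 → 16 → 19).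

**Steps most likely to fail**

Step 10.
- Enolate arylation between molecules may outpace ring closure and lead to chain growth and cyclodimerisation.
- The arylpalladium intermediate may be reduced with loss of bromine.
- The catalyst may decay during the long addition.

The fallback replaces the enolate coupling by a macrocyclic Heck reaction, a known way to close large rings, and sets out from 14. NaBH4 in MeOH/THF should reduce the ketone to the racemic open-chain 1-arylethanol F1. Catalytic p-TsOH in warm, dilute toluene with a radical inhibitor should dehydrate it to the ring A styrene F2. An intramolecular Heck reaction (Pd(OAc)2, P(o-tol)3, K2CO3, DMF, 100 °C, slow addition) should then bond the terminal vinyl carbon to C3 of ring D and give the macrocyclic E-stilbene benzyl ether F3. Hydrogenation over 10% Pd/C in EtOAc/EtOH saturates the alkene and removes the benzyl group, so the fallback comes back to the route at 19.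

Step 11.
- The reduction may stall at the benzylic alcohol stage.
- The alcohol may be diverted to a sluggish ethyl ether in the acidic ethanol.
- Phosphine residues from step 10 may slow the catalyst.

The fallback separates the two tasks and sets out from 16. Ionic hydrogenation with Et3SiH and CF3CO2H in CH2Cl2 (0 °C to rt) is a known deoxygenation of electron-rich aryl ketones that runs through the para-methoxybenzylic cation. It should give pakyonol benzyl ether F4. Neutral hydrogenolysis (H2, 10% Pd/C, EtOAc) then frees the phenol, and the fallback comes back to the route at 19.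

Step 8.
- Diimide may disproportionate faster than the conjugated 1,2-disubstituted alkene captures it, leaving the saturation incomplete.
- Slow opening of the ketal followed by condensation with the hydrazide would consume material.

The fallback removes both causes by changing the order and the reductant, and it sets out from 12. Hydrolysis with 1 M HCl in THF should give the open-chain stilbene methyl ketone F5. Homogeneous hydrogenation with RhCl(PPh3)3 under H2 (5 bar, toluene/EtOH, 50 °C) should then reduce only the alkene and leave the ketone, C–Br and O-benzyl intact. The fallback comes back to the route at 14.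

**Further compounds**
F1 | step 10 | 1-{3-[4-(2-{3-(benzyloxy)-4-(3-bromophenoxy)phenyl}ethyl)phenoxy]-4-methoxyphenyl}ethan-1-ol (racemic) | COc1ccc(C(C)O)cc1Oc1ccc(CCc2ccc(Oc3cccc(Br)c3)c(OCc3ccccc3)c2)cc1
F2 | step 10 | open-chain ring A styrene (vinyl in place of acetyl in 14) | COc1ccc(C=C)cc1Oc1ccc(CCc2ccc(Oc3cccc(Br)c3)c(OCc3ccccc3)c2)cc1
F3 | step 10 | macrocyclic E-stilbene benzyl ether (A–D bridge as CH=CH) | COc1ccc2cc1Oc1ccc(cc1)CCc1ccc(c(OCc3ccccc3)c1)Oc1cccc(c1)/C=C/2
F4 | step 11 | pakyonol benzyl ether | COc1ccc2cc1Oc1ccc(cc1)CCc1ccc(c(OCc3ccccc3)c1)Oc1cccc(c1)CC2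
F5 | step 8 | open-chain stilbene methyl ketone (E/Z mixture, geometry left open) | COc1ccc(C(C)=O)cc1Oc1ccc(C=Cc2ccc(Oc3cccc(Br)c3)c(OCc3ccccc3)c2)cc1
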